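The C1–C10 bond of the seven-membered ring is the one to cut. That ring has a single CH2, C7, lying between oxygen-bearing C6 and the C8=C9 alkene, directly across from the pair formed by quaternary C1 (angular methyl) and carbinol C10; this marks C6–C7–C8 as a former cyclopropane. A cis-divinylcyclopropane with a silyloxy group and the ketal-protected 2-methylcyclopentenyl unit on C6 and, on C8, a methyl and an (E)-2-(4-methoxybenzyloxy)vinyl group undergoes one thermal [3,3] shift. It closes the cycloheptadiene onto the five-membered ring, sets C1 and C10 stereospecifically and leaves C6 as a silyl enol ether. Ring fusion, C4 and C6 then follow by substrate control.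

Key step: step 11

Locants used below: C1 ring-fusion carbon with the angular methyl, C2 and C3 the five-ring CH2 groups, C4 the isopropyl carbinol, C5 the ring-fusion CH, C6 the aroyloxy carbon, C7 the seven-ring CH2, C8=C9 the ring alkene (methyl on C8), C10 the tigloyloxy carbon. β is the face of the C1 methyl, α the opposite face. TBS = tert-butyldimethylsilyl, PMB = 4-methoxybenzyl, pin = pinacolato.

Assumption: the copper carbenoid formed with the (R,R)-tert-butyl bis(oxazoline) ligand is taken to show towards diene 7 the carbenoid-face preference known for styrene; should the major trans ester prove to be the enantiomer of 9, the (S,S)-ligand is used instead.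

Step 1
Reactants: 1 3-methylcyclopent-2-en-1-one
Product: 2 2-iodo-3-methylcyclopent-2-en-1-one
Conditions: I2, pyridine, CH2Cl2, 0 °C to rt
Reagents that add atoms: iodine, II
Why: Johnson α-iodination of an enone (conjugate addition of pyridine, iodination of the enolate, elimination of pyridine) should place iodine on the α-carbon, the future C5.

Step 2
Reactants: 2 2-iodo-3-methylcyclopent-2-en-1-one
Product: 3 6-iodo-7-methyl-1,4-dioxaspiro[4.4]non-6-ene
Conditions: HOCH2CH2OH, p-TsOH·H2O (cat.), benzene, reflux, Dean–Stark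
Reagents that add atoms: ethylene glycol, OCCO
Why: Acid-catalysed ketalisation with azeotropic removal of water; α-halo enones give their dioxolanes without migration of the double bond, and the ketal masks C4 and allows the halogen–lithium exchange of step 3.

Step 3
Reactants: 3 6-iodo-7-methyl-1,4-dioxaspiro[4.4]non-6-ene
Product: 5 1-(7-methyl-1,4-dioxaspiro[4.4]non-6-en-6-yl)ethan-1-one, via alkenyllithium 4 (not isolated)
Conditions: n-BuLi, THF, −78 °C; then MeC(O)N(OMe)Me, −78 to 0 °C
Reagents that add atoms: N-methoxy-N-methylacetamide, CC(=O)N(C)OC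
Why: Iodine–lithium exchange gives the α-keto vinyl anion equivalent, and Weinreb acylation should stop at the ketone because the chelated tetrahedral adduct collapses only on work-up; this brings in C6 and C7.

Step 4
Reactants: 5 1-(7-methyl-1,4-dioxaspiro[4.4]non-6-en-6-yl)ethan-1-one
Product: 7 tert-butyldimethyl{[1-(7-methyl-1,4-dioxaspiro[4.4]non-6-en-6-yl)ethenyl]oxy}silane, via lithium enolate 6 (not isolated)
Conditions: LiN(i-Pr)2, THF, −78 °C; then TBSCl, DMPU, −78 to 0 °C
Reagents that add atoms: tert-butyldimethylsilyl chloride, CC(C)(C)[Si](C)(C)Cl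
Why: Kinetic deprotonation of the methyl ketone at its methyl group gives the cross-conjugated enolate and O-silylation the 2-silyloxydiene; TBS is preferred to a trimethylsilyl group so that the donor–acceptor cyclopropanes of steps 5 to 9 survive handling.

Step 5
Reactants: 7 tert-butyldimethyl{[1-(7-methyl-1,4-dioxaspiro[4.4]non-6-en-6-yl)ethenyl]oxy}silane; 8 ethyl diazoacetate
Product: 9 ethyl (1S,2R)-2-(TBS-oxy)-2-(7-methyl-1,4-dioxaspiro[4.4]non-6-en-6-yl)cyclopropane-1-carboxylate (ester trans to the cyclopentenyl group)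
Conditions: (CuOTf)2·C6H6 (1 mol %), (R,R)-t-Bu-box (2.2 mol %), CH2Cl2, 0 °C to rt, slow addition of 8
Reagents that add atoms: none
Why: Copper–bis(oxazoline) carbenoid cyclopropanation, known for silyl enol ethers, should attack only the electron-rich terminal alkene C6=C7; the ligand fixes the face of the carbenoid carbon C8 and the ester turns away from the bulky twisted cyclopentenyl group, which together set C6, the one centre that survives step 6, so any cis ester (opposite configuration at C6) is removed by chromatography.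

Step 6
Reactants: 9 ethyl (1S,2R)-2-(TBS-oxy)-2-(7-methyl-1,4-dioxaspiro[4.4]non-6-en-6-yl)cyclopropane-1-carboxylate
Product: 11 ethyl (1R,2S)-2-(TBS-oxy)-1-methyl-2-(7-methyl-1,4-dioxaspiro[4.4]non-6-en-6-yl)cyclopropane-1-carboxylate (methyl cis to the silyloxy group), via ester enolate 10 (not isolated)
Conditions: LiN(i-Pr)2, DMPU, THF, −78 to −40 °C; then MeI, −78 °C
Reagents that add atoms: iodomethane, CI
Why: Ester enolate alkylation, established for 2-silyloxycyclopropanecarboxylates: C8 is planarised and iodomethane should enter on the face away from the cyclopentenyl group, which covers its own side of the three-membered ring, so the ester ends cis to the cyclopentenyl group as the [3,3] shift requires, a relationship that direct cyclopropanation with a 2-diazopropanoate would not favour on steric grounds.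

Step 7
Reactants: 11 ethyl (1R,2S)-2-(TBS-oxy)-1-methyl-2-(7-methyl-1,4-dioxaspiro[4.4]non-6-en-6-yl)cyclopropane-1-carboxylate
Product: 12 [(1S,2R)-2-(TBS-oxy)-1-methyl-2-(7-methyl-1,4-dioxaspiro[4.4]non-6-en-6-yl)cyclopropyl]methanol
Conditions: i-Bu2AlH, CH2Cl2, −78 to 0 °C; Rochelle salt work-up
Reagents that add atoms: none
Why: Hydride reduction of the ester to the primary alcohol under non-acidic conditions that leave the silyl ether, the ketal and the donor–acceptor cyclopropane untouched.

Step 8
Reactants: 12 [(1S,2R)-2-(TBS-oxy)-1-methyl-2-(7-methyl-1,4-dioxaspiro[4.4]non-6-en-6-yl)cyclopropyl]methanol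
Product: 13 (1R,2R)-2-(TBS-oxy)-1-methyl-2-(7-methyl-1,4-dioxaspiro[4.4]non-6-en-6-yl)cyclopropane-1-carbaldehyde
Conditions: Dess–Martin periodinane, pyridine, CH2Cl2, 0 °C
Reagents that add atoms: none
Why: Buffered Dess–Martin oxidation gives the non-enolisable aldehyde, which is used cold and at once because cis-2-alkenylcyclopropanecarbaldehydes can equilibrate with dihydrooxepines on standing.

Step 9
Reactants: 13 (1R,2R)-2-(TBS-oxy)-1-methyl-2-(7-methyl-1,4-dioxaspiro[4.4]non-6-en-6-yl)cyclopropane-1-carbaldehyde
Product: 14 tert-butyldimethyl{[(1R,2S)-2-methyl-1-(7-methyl-1,4-dioxaspiro[4.4]non-6-en-6-yl)-2-[(E)-2-(4,4,5,5-tetramethyl-1,3,2-dioxaborolan-2-yl)ethenyl]cyclopropyl]oxy}silane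
Conditions: CH2(Bpin)2, lithium 2,2,6,6-tetramethylpiperidide, THF, 0 °C; then 13, −78 °C to rt
Reagents that add atoms: bis(4,4,5,5-tetramethyl-1,3,2-dioxaborolan-2-yl)methane, CC1(C)OB(CB2OC(C)(C)C(C)(C)O2)OC1(C)C
Why: Boron–Wittig olefination: the lithiated geminal bis(boronate) adds to the aldehyde and syn B–O elimination from the less crowded adduct should give the trans-alkenylboronate, which fixes the (E) geometry of C9=C10 and brings in C10.

Step 10
Reactants: 14 (E)-alkenylboronate of step 9; 15 4-methoxybenzyl alcohol
Product: 16 tert-butyl{[(1R,2S)-2-[(E)-2-[(4-methoxyphenyl)methoxy]ethenyl]-2-methyl-1-(7-methyl-1,4-dioxaspiro[4.4]non-6-en-6-yl)cyclopropyl]oxy}dimethylsilane (the two alkenyl groups cis)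
Conditions: Cu(OAc)2 (2 equiv), Et3N, 15 (excess), 4 Å molecular sieves, CH2Cl2, rt, air
Reagents that add atoms: none
Why: Copper-mediated oxidative C–O coupling of an alkenyl pinacolboronate with an alcohol (Chan–Lam–Evans type) runs at room temperature with retention of alkene geometry, so the (E)-enol ether should form as a single isomer without acid or heat, which an alkoxymethylene Wittig reaction would not secure.

Step 11
Reactants: 16 cis-divinylcyclopropane of step 10
Product: 17 (1R,10S)-6-(TBS-oxy)-10α-(PMB-oxy)-1β,8-dimethyl hydroazulene-5,8-diene 4-ethylene ketal (route locants; C5=C6 silyl enol ether, C8=C9 alkene)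
Conditions: toluene, 110–140 °C, sealed tube, 2,6-di-tert-butyl-4-methylphenol (cat.), base-washed glass
Reagents that add atoms: none
Why: On heating, the cis-divinylcyclopropane should pass through the boat-shaped six-centre transition state in which the cyclopentene alkene C1=C5 and the enol ether alkene C9=C10 both lie over the three-membered ring; the C6–C8 σ bond breaks as C1–C10 forms and the π bonds move to C5=C6 and C8=C9, a concerted [3,3] sigmatropic shift driven by loss of ring strain and assisted by the C6 silyloxy donor. The closest known reaction type is the divinylcyclopropane–cycloheptadiene (Cope) rearrangement of 2-silyloxy-substituted cis-divinylcyclopropanes, which tolerates Z-substituted and fully substituted termini at raised temperature. The seven-membered ring (C1, C5, C6, C7, C8, C9, C10) closes by suprafacial bonding between the alkene termini C1 and C10, a formal 3+4 ring enlargement annulated to the five-membered ring. C1 and C10 are set stereospecifically: the configuration at C6 and C8 decides which alkene faces meet, and the (E)-enol ether places the PMB-oxy group outside and the C1 methyl inside the boat, so O10 ends α, anti to the β methyl (1R,10S). The step needs the two alkenyl groups cis on the cyclopropane (steps 5 and 6), a pure (E)-enol ether (steps 9 and 10) and a [3,3] shift that outruns ene-type ring opening by the hydrogens of the inside methyl, which the silyloxy donor and a moderate temperature should secure.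

Step 12
Reactants: 17 bicyclic silyl enol ether of step 11
Product: 19 C6 alcohol of the cis-fused 4-ketal (C5–H β; C6 epimers; C10 OPMB α), via cis-fused ketone 18 (not isolated)
Conditions: Bu4NF, AcOH, THF, 0 °C; then NaBH4, MeOH, 0 °C
Reagents that add atoms: none
Why: Fluoride cleavage of the silyl enol ether and kinetic protonation of the enolate at C5 on the face away from C10 and the bulk of the seven-membered ring (syn to the C1 methyl) should give the cis ring fusion, and borohydride reduction then masks C6 as an alcohol whose configuration is of no consequence because C6 is re-oxidised in step 15.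

Step 13
Reactants: 19 C6 alcohol of the cis-fused 4-ketal
Product: 20 cis-fused 6-hydroxy 4-ketone (C10 OPMB α)
Conditions: pyridinium p-toluenesulfonate (cat.), acetone/H2O, 50 °C
Reagents that add atoms: water, O
Why: Mild acid-catalysed ketal hydrolysis that should leave the allylic PMB ether and the β-hydroxy ketone intact, the cis ring fusion being kept as the favoured arrangement at the enolisable C5 next to the angular methyl.

Step 14
Reactants: 20 cis-fused 6-hydroxy 4-ketone
Product: 21 4α-hydroxy-4β-isopropyl 6-alcohol (4R; C6 epimers; C10 OPMB α)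
Conditions: i-PrMgCl, anhydrous CeCl3, THF, −78 °C
Reagents that add atoms: isopropylmagnesium chloride, CC(C)[Mg]Cl
Why: Organocerium (Imamoto) 1,2-addition suppresses enolisation at C5 and β-hydride reduction; after the first equivalent has formed the C6 alkoxide, isopropyl should add to the C4 carbonyl from the convex β face, anti to the adjacent C5–C6 bond of the cis-fused bicycle, which sets C4 (R) with the hydroxyl α.

Step 15
Reactants: 21 4α-hydroxy-4β-isopropyl 6-alcohol
Product: 22 4α-hydroxy-4β-isopropyl 6-ketone (cis-fused β-hydroxy ketone; C10 OPMB α)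
Conditions: Dess–Martin periodinane, NaHCO3, CH2Cl2, 0 °C to rt
Reagents that add atoms: none
Why: Dess–Martin oxidation of the only secondary alcohol; the tertiary C4 hydroxyl, the PMB ether and the alkene are inert and the buffered medium avoids retro-aldol cleavage.

Step 16
Reactants: 22 4α-hydroxy-4β-isopropyl 6-ketone
Product: 23 (1R,4R,5S,6S,10S)-4α,6β-diol with C10 OPMB α
Conditions: Me4NBH(OAc)3, MeCN/AcOH, −20 to 0 °C
Reagents that add atoms: none
Why: Hydroxyl-directed reduction (Evans–Saksena): the C4 hydroxyl binds the triacetoxyborohydride and should deliver hydride through a six-membered transition state to the C6 face syn to the C4–C5 bond, so the new hydroxyl ends β (cis to H5, 6S), the epimer that external hydride attack anti to C4 would not give.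

Step 17
Reactants: 24 4-hydroxybenzoic acid
Product: 26 4-(TBS-oxy)benzoic acid, via bis-silyl derivative 25 (not isolated)
Conditions: TBSCl (2.2 equiv), imidazole, DMF, rt; then AcOH/THF/H2O, rt
Reagents that add atoms: tert-butyldimethylsilyl chloride, CC(C)(C)[Si](C)(C)Cl
Why: Silylation of both acidic groups followed by selective hydrolysis of the far more labile silyl ester gives the phenol-protected acid; a silyl ether is chosen because it cannot transfer an acyl group during the later tigloylation.

Step 18
Reactants: 23 (1R,4R,5S,6S,10S)-4α,6β-diol; 26 4-(TBS-oxy)benzoic acid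
Product: 27 6β-[4-(TBS-oxy)benzoyloxy] 4α-alcohol with C10 OPMB α
Conditions: DCC, DMAP, CH2Cl2, rt
Reagents that add atoms: none
Why: Steglich esterification should acylate only the secondary C6 hydroxyl, the tertiary C4 hydroxyl being inert, and placing this step after the isopropyl addition keeps the ester away from organometallic reagents and from β-elimination next to a C4 ketone.

Step 19
Reactants: 27 6β-[4-(TBS-oxy)benzoyloxy] 4α-alcohol with C10 OPMB α
Product: 28 6β-[4-(TBS-oxy)benzoyloxy] 4α,10α-diol
Conditions: DDQ, CH2Cl2/pH 7 phosphate buffer, 0 °C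
Reagents that add atoms: none
Why: Oxidative PMB cleavage (hydride abstraction to the oxocarbenium ion, then hydrolysis) under cold buffered conditions should free the C10 hydroxyl without over-oxidising the hindered allylic alcohol or touching the aryl silyl ether.

Step 20
Reactants: 28 6β-[4-(TBS-oxy)benzoyloxy] 4α,10α-diol; 29 tiglic acid
Product: 31 10α-tiglate 6β-[4-(TBS-oxy)benzoate] 4α-alcohol, via mixed anhydride 30 (not isolated)
Conditions: 2,4,6-Cl3C6H2COCl, Et3N, toluene, rt; then 28, DMAP, 60 °C
Reagents that add atoms: none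
Why: Yamaguchi esterification through the mixed anhydride and the acylpyridinium ion should force acylation of the hindered allylic C10 hydroxyl next to quaternary C1; the tertiary alcohol stays free and the (E)-tiglate is the stable alkene isomer.

Step 21
Reactants: 31 10α-tiglate 6β-[4-(TBS-oxy)benzoate] 4α-alcohol
Product: 32 target CNP0273650.3
Conditions: Bu4NF, AcOH, THF, 0 °C
Reagents that add atoms: none
Why: Buffered fluoride cleavage of the aryl silyl ether, much faster than any reaction of the two esters or the tertiary alcohol, frees the phenol and should complete the target.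

Compound list
1 | 3-methylcyclopent-2-en-1-one | CC1=CC(=O)CC1 | starting material
2 | 2-iodo-3-methylcyclopent-2-en-1-one | CC1=C(I)C(=O)CC1 | intermediate
3 | 6-iodo-7-methyl-1,4-dioxaspiro[4.4]non-6-ene | CC1=C(I)C2(CC1)OCCO2 | intermediate
4 | (7-methyl-1,4-dioxaspiro[4.4]non-6-en-6-yl)lithium | [Li]C1=C(C)CCC12OCCO2 | intermediate
5 | 1-(7-methyl-1,4-dioxaspiro[4.4]non-6-en-6-yl)ethan-1-one | CC(=O)C1=C(C)CCC12OCCO2 | intermediate
6 | lithium 1-(7-methyl-1,4-dioxaspiro[4.4]non-6-en-6-yl)ethen-1-olate | [Li]OC(=C)C1=C(C)CCC12OCCO2 | intermediate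
7 | tert-butyldimethyl{[1-(7-methyl-1,4-dioxaspiro[4.4]non-6-en-6-yl)ethenyl]oxy}silane | C=C(O[Si](C)(C)C(C)(C)C)C1=C(C)CCC12OCCO2 | intermediate
8 | ethyl diazoacetate | CCOC(=O)C=[N+]=[N-] | starting material
9 | ethyl (1S,2R)-2-(TBS-oxy)-2-(7-methyl-1,4-dioxaspiro[4.4]non-6-en-6-yl)cyclopropane-1-carboxylate (ester trans to cyclopentenyl) | CC1=C([C@@]2(O[Si](C)(C)C(C)(C)C)C[C@@H]2C(=O)OCC)C3(CC1)OCCO3 | intermediate
10 | lithium enolate of 9 (C8 planar, C6 unchanged) | CCOC(O[Li])=C1C[C@]1(O[Si](C)(C)C(C)(C)C)C1=C(C)CCC12OCCO2 | intermediate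
11 | ethyl (1R,2S)-2-(TBS-oxy)-1-methyl-2-(7-methyl-1,4-dioxaspiro[4.4]non-6-en-6-yl)cyclopropane-1-carboxylate (ester cis to cyclopentenyl) | CC1=C([C@@]2(O[Si](C)(C)C(C)(C)C)C[C@@]2(C)C(=O)OCC)C3(CC1)OCCO3 | intermediate
12 | [(1S,2R)-2-(TBS-oxy)-1-methyl-2-(7-methyl-1,4-dioxaspiro[4.4]non-6-en-6-yl)cyclopropyl]methanol | CC1=C([C@@]2(O[Si](C)(C)C(C)(C)C)C[C@@]2(C)CO)C3(CC1)OCCO3 | intermediate
13 | (1R,2R)-2-(TBS-oxy)-1-methyl-2-(7-methyl-1,4-dioxaspiro[4.4]non-6-en-6-yl)cyclopropane-1-carbaldehyde | CC1=C([C@@]2(O[Si](C)(C)C(C)(C)C)C[C@@]2(C)C=O)C3(CC1)OCCO3 | intermediate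
14 | tert-butyldimethyl{[(1R,2S)-2-methyl-1-(7-methyl-1,4-dioxaspiro[4.4]non-6-en-6-yl)-2-[(E)-2-(4,4,5,5-tetramethyl-1,3,2-dioxaborolan-2-yl)ethenyl]cyclopropyl]oxy}silane | CC1=C([C@@]2(O[Si](C)(C)C(C)(C)C)C[C@@]2(C)/C=C/B4OC(C)(C)C(C)(C)O4)C3(CC1)OCCO3 | intermediate
15 | 4-methoxybenzyl alcohol | COc1ccc(CO)cc1 | starting material
16 | tert-butyl{[(1R,2S)-2-[(E)-2-[(4-methoxyphenyl)methoxy]ethenyl]-2-methyl-1-(7-methyl-1,4-dioxaspiro[4.4]non-6-en-6-yl)cyclopropyl]oxy}dimethylsilane | CC1=C([C@@]2(O[Si](C)(C)C(C)(C)C)C[C@@]2(C)/C=C/OCc2ccc(OC)cc2)C3(CC1)OCCO3 | intermediate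
17 | (1R,10S)-6-(TBS-oxy)-10α-(PMB-oxy)-1β,8-dimethyl hydroazulene-5,8-diene 4-ethylene ketal (route locants) | COc1ccc(cc1)CO[C@H]1C=C(C)CC(O[Si](C)(C)C(C)(C)C)=C2[C@@]1(C)CCC23OCCO3 | intermediate
18 | cis-fused 6-ketone 4-ethylene ketal (C5–H β, C10 OPMB α) | COc1ccc(cc1)CO[C@H]1C=C(C)CC(=O)[C@@H]2[C@@]1(C)CCC23OCCO3 | intermediate
19 | cis-fused 6-alcohol 4-ethylene ketal (C6 epimers) | COc1ccc(cc1)CO[C@H]1C=C(C)CC(O)[C@@H]2[C@@]1(C)CCC23OCCO3 | intermediate
20 | cis-fused 6-hydroxy 4-ketone (C6 epimers) | COc1ccc(cc1)CO[C@H]1C=C(C)CC(O)[C@@H]2[C@@]1(C)CCC2=O | intermediate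
21 | 4α-hydroxy-4β-isopropyl 6-alcohol (4R; C6 epimers) | COc1ccc(cc1)CO[C@H]1C=C(C)CC(O)[C@@H]2[C@@]1(C)CC[C@@]2(O)C(C)C | intermediate
22 | 4α-hydroxy-4β-isopropyl 6-ketone | COc1ccc(cc1)CO[C@H]1C=C(C)CC(=O)[C@@H]2[C@@]1(C)CC[C@@]2(O)C(C)C | intermediate
23 | (1R,4R,5S,6S,10S)-4α,6β-diol, C10 OPMB α | COc1ccc(cc1)CO[C@H]1C=C(C)C[C@H](O)[C@@H]2[C@@]1(C)CC[C@@]2(O)C(C)C | intermediate
24 | 4-hydroxybenzoic acid | OC(=O)c1ccc(O)cc1 | starting material
25 | tert-butyldimethylsilyl 4-(TBS-oxy)benzoate | CC(C)(C)[Si](C)(C)OC(=O)c1ccc(O[Si](C)(C)C(C)(C)C)cc1 | intermediate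
26 | 4-(TBS-oxy)benzoic acid | CC(C)(C)[Si](C)(C)Oc1ccc(C(=O)O)cc1 | intermediate
27 | 6β-[4-(TBS-oxy)benzoyloxy] 4α-alcohol, C10 OPMB α | COc1ccc(cc1)CO[C@H]1C=C(C)C[C@H](OC(=O)c2ccc(O[Si](C)(C)C(C)(C)C)cc2)[C@@H]2[C@@]1(C)CC[C@@]2(O)C(C)C | intermediate
28 | 6β-[4-(TBS-oxy)benzoyloxy] 4α,10α-diol | O[C@H]1C=C(C)C[C@H](OC(=O)c2ccc(O[Si](C)(C)C(C)(C)C)cc2)[C@@H]2[C@@]1(C)CC[C@@]2(O)C(C)C | intermediate
29 | tiglic acid, (E)-2-methylbut-2-enoic acid | C/C=C(\C)C(=O)O | starting material
30 | tiglic 2,4,6-trichlorobenzoic anhydride | C/C=C(\C)C(=O)OC(=O)c1c(Cl)cc(Cl)cc1Cl | intermediate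
31 | 10α-tiglate 6β-[4-(TBS-oxy)benzoate] 4α-alcohol | C/C=C(\C)C(=O)O[C@H]1C=C(C)C[C@H](OC(=O)c2ccc(O[Si](C)(C)C(C)(C)C)cc2)[C@@H]2[C@@]1(C)CC[C@@]2(O)C(C)C | intermediate
32 | CNP0273650.3, (1R,4R,5S,6S,10S)-4α-hydroxy-4β-isopropyl-1β,8-dimethyl-6β-(4-hydroxybenzoyloxy)-10α-[(E)-2-methylbut-2-enoyloxy] cis-hydroazulen-8-ene (route locants) | C/C=C(\C)C(=O)O[C@H]1C=C(C)C[C@H](OC(=O)c2ccc(O)cc2)[C@@H]2[C@@]1(C)CC[C@@]2(O)C(C)C | target

Total step count: 21. Longest linear sequence: 20 steps (steps 1 to 16 and 18 to 21, from 1 to 32).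

Steps most likely to fail

Step 11. The inside methyl on C1 raises the boat transition state, so ene-type ring opening (hydrogen transfer from that methyl to C8 with cleavage of C6–C8) or slow thermal decay of the doubly donor-substituted system may compete with ring closure. The fallback sets out from alkenylboronate 14 and rejoins the route at 17. Heating 14 itself should bring about the same [3,3] shift on a polarity-matched system (donor on C6, boron acceptor on the C10 terminus) that carries no labile enol ether. This should give the C10 pinacolboronate F1, with boron α because it sits outside in the boat. NaBO3·4H2O in THF/H2O should then oxidise the C–B bond with retention to the 10α-allylic alcohol F2. NaH and 4-methoxybenzyl chloride (Bu4NI, THF) should convert F2 into 17; step 10 is then not needed.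

Step 5. Enantioface discrimination or trans/cis control may be weak with the hindered, twisted diene (the cis ester carries the opposite configuration at C6), and carbene dimerisation may outpace cyclopropanation. The fallback sets out from 7 and rejoins at 9. Cyclopropanation with 8 under Rh2(OAc)4, which is not enantioselective, should give the trans ester as the racemate, that is 9 together with its enantiomer F3. The two are separated by preparative chromatography on a chiral stationary phase, so resolution replaces asymmetric catalysis.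

Step 16. The hindered tertiary C4 hydroxyl may exchange onto boron too slowly, so that internal hydride delivery does not take place or a background reduction erodes the selectivity. The fallback sets out from 22 and rejoins at 27. LiBH(s-Bu)3 (THF, −78 °C) should attack C6 from the open β face and give the 6α-alcohol F4. Mitsunobu esterification of F4 with acid 26 (PPh3, diisopropyl azodicarboxylate, toluene) should invert C6 and install the aroyl group in one operation, giving 27; step 18 is then not needed.

Further compounds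
F1 | step 11 | C10α pinacolboronate analogue of 17 (Bpin in place of OPMB) | CC1(C)OB(OC1(C)C)[C@H]1C=C(C)CC(O[Si](C)(C)C(C)(C)C)=C2[C@@]1(C)CCC23OCCO3
F2 | step 11 | 10α-allylic alcohol with C6 TBS enol ether and 4-ketal | O[C@H]1C=C(C)CC(O[Si](C)(C)C(C)(C)C)=C2[C@@]1(C)CCC23OCCO3
F3 | step 5 | ethyl (1R,2S)-2-(TBS-oxy)-2-(7-methyl-1,4-dioxaspiro[4.4]non-6-en-6-yl)cyclopropane-1-carboxylate (enantiomer of 9) | CC1=C([C@]2(O[Si](C)(C)C(C)(C)C)C[C@H]2C(=O)OCC)C3(CC1)OCCO3
F4 | step 16 | 4α,6α-diol, C10 OPMB α (6-epimer of 23) | COc1ccc(cc1)CO[C@H]1C=C(C)C[C@@H](O)[C@@H]2[C@@]1(C)CC[C@@]2(O)C(C)C
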